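**Retrosynthetic overview**
1. The phenol is freed last by chemoselective aminolysis of an aryl acetate; the benzylic acetate stays in place.
2. Key disconnection, C7–OAc: the bond is made directly from the benzylic C7–H of the (8R,8'R)-dibenzylbutane. The aryl acetate on the other ring switches C7' off, and C8 together with a chiral copper catalyst fixes the face.
3. C8 and C8' are set together by one double asymmetric hydrogenation of the (E,E)-1,4-diaryl-2,3-dimethylbuta-1,3-diene.
4. The skeleton comes from two successive Heck arylations of 2,3-dimethylbuta-1,3-diene, with 4-bromoveratrole and with 4-bromoguaiacol (acetylated in the flask).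
5. No ring is formed; both benzene rings are bought.

Assumption: lignan locants are used in the text (C7 = carbon bearing OAc, C8 and C8' = the two CH(CH3), C7' = CH2 next to the guaiacyl ring), so the target is 7R,8S,8'R. The sense of induction of both chiral catalysts is assigned from the closest models, and both ligand antipodes are on sale.

Step 1
Reactants: 1 4-bromo-1,2-dimethoxybenzene; 2 2,3-dimethylbuta-1,3-diene
Product: 3 4-[(1E)-2,3-dimethylbuta-1,3-dien-1-yl]-1,2-dimethoxybenzene
Conditions: Pd(OAc)2 (2 mol %), P(o-tol)3 (6 mol %), NaOAc (1.5 equiv), 2 (5 equiv), BHT (1 mol %), DMAc, 120 °C, sealed tube, 16 h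
Reagents that add atoms: none
Why: Mizoroki–Heck arylation of a conjugated diene, in which aryl-palladium adds to a terminal CH2 and β-hydride elimination from the new benzylic CH2 of the allyl-palladium gives the conjugated (E)-aryl diene (aryl trans to the dienyl chain), while the fivefold excess of cheap 2 holds back double arylation; no stereocenter is formed.

Step 2
Reactants: 3 4-[(1E)-2,3-dimethylbuta-1,3-dien-1-yl]-1,2-dimethoxybenzene; 4 4-bromo-2-methoxyphenol
Product: 6 4-[(1E,3E)-4-(3,4-dimethoxyphenyl)-2,3-dimethylbuta-1,3-dien-1-yl]-2-methoxyphenyl acetate, via 4-bromo-2-methoxyphenyl acetate 5 (not isolated)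
Conditions: 4, Ac2O (1.1 equiv), NaOAc (2.6 equiv), DMAc, 60 °C, 30 min; then 3 (1.0 equiv), Pd(OAc)2 (2 mol %), P(o-tol)3 (6 mol %), 120 °C, 16 h; recrystallise from EtOH
Reagents that add atoms: acetic anhydride, CC(=O)OC(C)=O
Why: NaOAc-promoted O-acetylation first masks the phenol (acetate as base can only exchange with an aryl acetate, not remove it), and a second Mizoroki–Heck reaction then arylates the only terminal CH2 left in 3, with β-hydride elimination giving the fully conjugated, crystallisable (E,E)-diene; no stereocenter is formed.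

Step 3
Reactants: 6 4-[(1E,3E)-4-(3,4-dimethoxyphenyl)-2,3-dimethylbuta-1,3-dien-1-yl]-2-methoxyphenyl acetate
Product: 7 4-[(2R,3R)-4-(3,4-dimethoxyphenyl)-2,3-dimethylbutyl]-2-methoxyphenyl acetate
Conditions: [Ir(cod)((S)-tBu-PHOX)]BArF (1 mol %), H2 (50 bar), CH2Cl2, 25 °C, 24 h
Reagents that add atoms: none
Why: Iridium N,P-ligand asymmetric hydrogenation of unfunctionalised (E)-trisubstituted aryl alkenes, in which the two ArCH=C(CH3) units are twisted out of conjugation and offer the same enantioface, so the (S)-ligand, which gives the (R)-alkane from (E)-1,2-diphenylpropene (same priority order at the new center), sets C8 and C8' as R,R, and the double reduction raises the ee at the cost of a little separable erythro isomer.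

Step 4
Reactants: 7 4-[(2R,3R)-4-(3,4-dimethoxyphenyl)-2,3-dimethylbutyl]-2-methoxyphenyl acetate
Product: 8 (1R,2S,3R)-4-[4-(acetyloxy)-3-methoxyphenyl]-1-(3,4-dimethoxyphenyl)-2,3-dimethylbutyl acetate
Conditions: Cu(OAc)2 (10 mol %), (3aR,3a'R,8aS,8a'S)-2,2'-(cyclopropane-1,1-diyl)bis(3a,8a-dihydro-8H-indeno[1,2-d]oxazole) (12 mol %), 4CzIPN (2 mol %), n-Bu4NOAc (1 equiv, electrolyte and buffer, regenerated from AcOH at the cathode), AcOH/MeCN 1:4, undivided cell, graphite-felt anode, Pt cathode, 2 mA, 2.2 F/mol, 450 nm LEDs, 5 °C
Reagents that add atoms: acetic acid, CC(=O)O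
Why: Proposed new method: excited 4CzIPN (or its radical cation after quenching by divalent copper) oxidises only the veratryl ring (about +1.3 V against about +1.8 V vs SCE for the acetoxy-anisole ring), biacetate deprotonates the radical cation at C7, the benzylic radical is captured by the chiral divalent copper acetate and C–O reductive elimination from trivalent copper delivers the acetate, while the anode only returns monovalent to divalent copper and AcOH is reduced to H2 at Pt; C7 is set as R because in the A(1,3)-minimised conformer (C8–H eclipsing the aryl plane) only the face anti to the CH(CH3)CH2Ar group is open, a bias that the ligand is chosen to reinforce and that still holds if the radical is over-oxidised to the free cation in the acetate-rich buffer; the closest known reaction types are the photoelectrochemical copper/bis(oxazoline) radical-relay benzylic C–H cyanation and the Kharasch–Sosnovsky acyloxylation.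

Step 5
Reactants: 8 (1R,2S,3R)-4-[4-(acetyloxy)-3-methoxyphenyl]-1-(3,4-dimethoxyphenyl)-2,3-dimethylbutyl acetate
Product: 9 (1R,2S,3R)-1-(3,4-dimethoxyphenyl)-4-(4-hydroxy-3-methoxyphenyl)-2,3-dimethylbutyl acetate
Conditions: pyrrolidine (1.2 equiv), CH2Cl2, 0 °C to rt, 30 min
Reagents that add atoms: none
Why: Chemoselective aminolysis (acyl transfer to a secondary amine), in which the aryl acetate with its phenoxide leaving group reacts orders of magnitude faster than the hindered secondary benzylic acetate, and the non-acidic medium cannot ionise C7–O, so no stereocenter is touched.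

**Compound list**
1 | 4-bromo-1,2-dimethoxybenzene | COc1ccc(Br)cc1OC | starting material
2 | 2,3-dimethylbuta-1,3-diene | C=C(C)C(C)=C | starting material
3 | 4-[(1E)-2,3-dimethylbuta-1,3-dien-1-yl]-1,2-dimethoxybenzene | COc1ccc(/C=C(\C)C(C)=C)cc1OC | intermediate
4 | 4-bromo-2-methoxyphenol | COc1cc(Br)ccc1O | starting material
5 | 4-bromo-2-methoxyphenyl acetate | COc1cc(Br)ccc1OC(C)=O | intermediate
6 | 4-[(1E,3E)-4-(3,4-dimethoxyphenyl)-2,3-dimethylbuta-1,3-dien-1-yl]-2-methoxyphenyl acetate | COc1cc(/C=C(\C)/C(C)=C/c2ccc(OC)c(OC)c2)ccc1OC(C)=O | intermediate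
7 | 4-[(2R,3R)-4-(3,4-dimethoxyphenyl)-2,3-dimethylbutyl]-2-methoxyphenyl acetate | COc1cc(C[C@@H](C)[C@H](C)Cc2ccc(OC)c(OC)c2)ccc1OC(C)=O | intermediate
8 | (1R,2S,3R)-4-[4-(acetyloxy)-3-methoxyphenyl]-1-(3,4-dimethoxyphenyl)-2,3-dimethylbutyl acetate | COc1cc(C[C@@H](C)[C@H](C)[C@@H](OC(C)=O)c2ccc(OC)c(OC)c2)ccc1OC(C)=O | intermediate
9 | (1R,2S,3R)-1-(3,4-dimethoxyphenyl)-4-(4-hydroxy-3-methoxyphenyl)-2,3-dimethylbutyl acetate | COc1cc(C[C@@H](C)[C@H](C)[C@@H](OC(C)=O)c2ccc(OC)c(OC)c2)ccc1O | target

**Total step count:** 5. **Longest linear sequence:** 5 (1 → 3 → 6 → 7 → 8 → 9).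

**The three steps most likely to fail**

The proposed new step 4 carries the most risk.
- The C7 cation may close onto the other ring to give an aryltetralin.
- Acetate may attack the veratryl ring instead of acting as a base.
- Acetate may itself be oxidised.
- The copper ligand may add little to the substrate bias.

The fallback uses known chemistry only. It sets out from 7 and comes back at 9, so that 8 and step 5 are not needed. DDQ (2.2 equiv) in wet 1,4-dioxane, the known benzylic oxidation of 4-alkylveratroles with the same electronic site control, gives 4-[(2R,3S)-4-(3,4-dimethoxyphenyl)-2,3-dimethyl-4-oxobutyl]-2-methoxyphenyl acetate F1. LiAlH4 in THF (−78 to 0 °C) reduces the ketone under Felkin–Anh control to the 7S alcohol and removes the aryl acetate, giving 4-[(2R,3S,4S)-4-(3,4-dimethoxyphenyl)-4-hydroxy-2,3-dimethylbutyl]-2-methoxyphenol F2. A Mitsunobu esterification (PPh3, DIAD, AcOH, toluene, 0 °C) leaves the free phenol alone and forms the C7–O bond with inversion to give 9. Any SN1 leakage ends at the same 7R epimer through the A(1,3) model.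

Step 3 is second. The hindered diene may be reduced slowly, may undergo 1,4-addition to an inert tetrasubstituted alkene, or may give too much erythro isomer in the second, allylically branched reduction. The fallback replaces asymmetric catalysis by resolution. It sets out from 6 and comes back at 7. Hydrogenation over Pd/C (H2, 1 atm, EtOAc) gives 4-[4-(3,4-dimethoxyphenyl)-2,3-dimethylbutyl]-2-methoxyphenyl acetate F3 as a mixture of stereoisomers. The (2R,3R)-isomer 7 is taken from it by preparative supercritical-fluid chromatography on an amylose tris(3,5-dimethylphenylcarbamate) phase. Throughput is low, but the method is certain.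

Step 1 is third. It combines an electron-rich aryl bromide, a volatile and polymerisable diene, and possible double arylation. Step 2 uses the same reaction on a non-volatile diene with a single reactive terminus and a more reactive bromide, so it is judged safer. The fallback builds the diene by carbonyl chemistry. It sets out from 1 and comes back at 3. A Heck reaction of 1 with methyl methacrylate (Pd(OAc)2, P(o-tol)3, NaOAc, DMAc, 120 °C) gives methyl (2E)-3-(3,4-dimethoxyphenyl)-2-methylprop-2-enoate F4. MeMgBr (2.5 equiv, THF, 0 °C) gives (3E)-4-(3,4-dimethoxyphenyl)-2,3-dimethylbut-3-en-2-ol F5. Mild acid-catalysed dehydration (PPTS, toluene, 60 °C) gives 3.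

**Further compounds**
F1 | step 4 | 4-[(2R,3S)-4-(3,4-dimethoxyphenyl)-2,3-dimethyl-4-oxobutyl]-2-methoxyphenyl acetate | COc1cc(C[C@@H](C)[C@H](C)C(=O)c2ccc(OC)c(OC)c2)ccc1OC(C)=O
F2 | step 4 | 4-[(2R,3S,4S)-4-(3,4-dimethoxyphenyl)-4-hydroxy-2,3-dimethylbutyl]-2-methoxyphenol | COc1cc(C[C@@H](C)[C@H](C)[C@H](O)c2ccc(OC)c(OC)c2)ccc1O
F3 | step 3 | 4-[4-(3,4-dimethoxyphenyl)-2,3-dimethylbutyl]-2-methoxyphenyl acetate (mixture of stereoisomers) | COc1cc(CC(C)C(C)Cc2ccc(OC)c(OC)c2)ccc1OC(C)=O
F4 | step 1 | methyl (2E)-3-(3,4-dimethoxyphenyl)-2-methylprop-2-enoate | COC(=O)/C(C)=C/c1ccc(OC)c(OC)c1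
F5 | step 1 | (3E)-4-(3,4-dimethoxyphenyl)-2,3-dimethylbut-3-en-2-ol | CC(C)(O)/C(C)=C/c1ccc(OC)c(OC)c1
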